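**Retrosynthetic overview**
- The usual chalcone/Algar–Flynn–Oyamada or Baker–Venkataraman ring construction is set aside. The key disconnection is the C2–C1' bond: a late C2–H zincation/Negishi arylation of a preformed 3-methoxychromone with 2-iodoanisole.
- 3,5,7,8-Tetramethoxychromone comes from an o-hydroxy-ω-methoxyacetophenone plus a C1 unit (DMF-DMA), so the 3-OMe is in place before the pyranone closes.
- That ketone comes from 1,2,3,5-tetramethoxybenzene and methoxyacetyl chloride by Friedel–Crafts acylation with in-flask ortho-demethylation.
- Ring order: ring A is bought, ring C (pyranone) is closed in step 2, ring B (bought) is attached last in step 3.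

Assumption: the target (3,5,7,8,2'-pentamethoxyflavone) is achiral. It has no stereocentre and the C2–aryl axis rotates freely, so no stereocontrol is needed and "single enantiomer" is met by the compound itself.

**Step 1**
Reactants: 1 1,2,3,5-tetramethoxybenzene; 2 methoxyacetyl chloride
Product: 4 1-(2-hydroxy-3,4,6-trimethoxyphenyl)-2-methoxyethan-1-one, via pentamethoxy ketone 3 (not isolated)
Conditions: AlCl3 (3 equiv), Et2O, 0 °C to rt, 24 h; then ice/aq. HCl
Reagents that add atoms: none
Why: Friedel–Crafts acylation goes to the only kind of free ring position (ortho/para to three OMe groups), and the AlCl3–carbonyl chelate then cleaves one ortho-methoxy group, expected to be the 2-OMe that is flanked by the 3-OMe and twisted out of conjugation (classical one-pot acylation/ortho-demethylation; ether tempers AlCl3 against decarbonylation of the methoxyacetyl cation).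

**Step 2**
Reactants: 4 1-(2-hydroxy-3,4,6-trimethoxyphenyl)-2-methoxyethan-1-one
Product: 6 3,5,7,8-tetramethoxy-4H-chromen-4-one, via enaminone 5 (not isolated)
Conditions: DMF-DMA (3 equiv), PhMe, 100 °C; concentrate; then AcOH, 60 °C
Reagents that add atoms: N,N-dimethylformamide dimethyl acetal (DMF-DMA), COC(OC)N(C)C
Why: Aminomethylenation of the activated α-methylene gives the enaminone, and acid-promoted addition of the phenol to the enamine carbon with loss of dimethylamine closes the pyranone (enaminone chromone synthesis, as in the deoxybenzoin-to-isoflavone reaction), with the 3-OMe carried in from the ketone.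

**Step 3**
Reactants: 6 3,5,7,8-tetramethoxy-4H-chromen-4-one; 7 2-iodoanisole
Product: 9 3,5,7,8-tetramethoxy-2-(2-methoxyphenyl)-4H-chromen-4-one, via chromonylzinc chloride 8 (not isolated)
Conditions: TMPZnCl·LiCl (1.3 equiv), THF, 25 °C, 1 h; then 7 (1.2 equiv), Pd(OAc)2 (3 mol%), SPhos (6 mol%), THF, 50 °C
Reagents that add atoms: none
Why: The hindered zinc amide removes the most acidic C–H, which is C2–H (α to the ring oxygen, next to the coordinating 3-OMe, C3 blocked, C6–H far less acidic), and the resulting heteroaryl zinc chloride undergoes Negishi cross-coupling with the aryl iodide; directed zincation of chromones followed by Negishi arylation is a known reaction type, applied here to a 3-methoxy substrate.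

**Compound list**
1 | 1,2,3,5-tetramethoxybenzene | COc1cc(OC)c(OC)c(OC)c1 | starting material
2 | methoxyacetyl chloride | COCC(=O)Cl | starting material
3 | 2-methoxy-1-(2,3,4,6-tetramethoxyphenyl)ethan-1-one | COCC(=O)c1c(OC)cc(OC)c(OC)c1OC | intermediate (not isolated)
4 | 1-(2-hydroxy-3,4,6-trimethoxyphenyl)-2-methoxyethan-1-one | COCC(=O)c1c(OC)cc(OC)c(OC)c1O | intermediate
5 | (Z)-3-(dimethylamino)-1-(2-hydroxy-3,4,6-trimethoxyphenyl)-2-methoxyprop-2-en-1-one (geometry of no consequence) | CO/C(=C\N(C)C)C(=O)c1c(OC)cc(OC)c(OC)c1O | intermediate (not isolated)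
6 | 3,5,7,8-tetramethoxy-4H-chromen-4-one | COc1coc2c(OC)c(OC)cc(OC)c2c1=O | intermediate
7 | 2-iodoanisole (1-iodo-2-methoxybenzene) | COc1ccccc1I | starting material
8 | chloro(3,5,7,8-tetramethoxy-4-oxo-4H-chromen-2-yl)zinc | COc1c([Zn]Cl)oc2c(OC)c(OC)cc(OC)c2c1=O | intermediate (not isolated)
9 | 3,5,7,8-tetramethoxy-2-(2-methoxyphenyl)-4H-chromen-4-one (achiral) | COc1ccccc1-c1oc2c(OC)c(OC)cc(OC)c2c(=O)c1OC | target

**Totals**
Total step count: 3. Longest linear sequence: 3 steps (1 → 4 → 6 → 9).

**Steps most likely to fail, with fallbacks**

Step 3 (key step) carries the most risk. Zincation may be incomplete, or the coupling may stall because both partners are ortho-substituted. The fallback abandons the C2–aryl disconnection and sets out from 4. O-Acylation of 4 with 2-methoxybenzoyl chloride (pyridine, DMAP, rt) gives 2-(2-methoxyacetyl)-3,5,6-trimethoxyphenyl 2-methoxybenzoate F3. Baker–Venkataraman acyl shift (KOH, pyridine, 50 °C) gives 1-(2-hydroxy-3,4,6-trimethoxyphenyl)-2-methoxy-3-(2-methoxyphenyl)propane-1,3-dione F4. Cyclodehydration (cat. H2SO4, AcOH, 80 °C) then comes back to the route at 9.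

Step 1 can fail in two ways: decarbonylation of the methoxyacetyl chloride–AlCl3 complex to a methoxymethyl cation, or cleavage of the wrong ortho-methoxy group. The identity of 4 must be checked by NOE: the lone aromatic H should see two OMe groups. The fallback sets out from 1 and replaces the electrophilic acylation with an anionic one. Ortho-lithiation between the two flanking methoxy groups (n-BuLi, TMEDA, THF, 0 °C) gives (2,3,4,6-tetramethoxyphenyl)lithium F1. Acylation with N,2-dimethoxy-N-methylacetamide (Weinreb ketone synthesis) gives 3, this time isolated. A separate chelation-controlled mono-demethylation (BCl3, CH2Cl2, −78 to 0 °C) comes back at 4. The regiochemical risk of the demethylation remains in this fallback.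

Step 2 can fail through sluggish condensation at the hindered α-methoxy methylene or through O-methylation of the phenol by DMF-DMA. The fallback sets out from 4 and uses a base-mediated Claisen formylation instead. Ethyl formate with NaH (THF, 0 °C to rt) gives, after acidic work-up, 2-hydroxy-3,5,7,8-tetramethoxychroman-4-one F2 as a diastereomer mixture. Acid dehydration (cat. TsOH, PhMe, 80 °C) erases both transient stereocentres and comes back at 6.

**Further compounds**
F1 | step 1 | (2,3,4,6-tetramethoxyphenyl)lithium | [Li]c1c(OC)cc(OC)c(OC)c1OC
F2 | step 2 | 2-hydroxy-3,5,7,8-tetramethoxychroman-4-one (racemic diastereomer mixture, stereocentres undefined) | COC1C(O)Oc2c(OC)c(OC)cc(OC)c2C1=O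
F3 | step 3 | 2-(2-methoxyacetyl)-3,5,6-trimethoxyphenyl 2-methoxybenzoate | COCC(=O)c1c(OC)cc(OC)c(OC)c1OC(=O)c1ccccc1OC
F4 | step 3 | 1-(2-hydroxy-3,4,6-trimethoxyphenyl)-2-methoxy-3-(2-methoxyphenyl)propane-1,3-dione (racemic, enolisable) | COC(C(=O)c1ccccc1OC)C(=O)c1c(OC)cc(OC)c(OC)c1O
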